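Thursday's run, with 9.4 mM of added ligand against Tuesday's 21 mM, lost substrate faster: its pseudo-first-order constant, read at 5.00 min, is 0.271 /min against Tuesday's 0.126 /min. The new flask carries Saturday's ligand and Thursday's coupling partner.

| flask | substrate | coupling partner | free catalyst | impurity | added ligand | remark |
|---|---|---|---|---|---|---|
| Thursday's | 0.10 M | 0.20 M | 5 mM | 0.76 mM | 9.4 mM | run made earlier |
| Tuesday's | 0.10 M | 0.20 M | 5 mM | 0.76 mM | 21 mM | run made earlier |
| Saturday's | 0.10 M | 0.10 M | 5 mM | 0.76 mM | 14 mM | run made earlier |
| flask | 0.10 M | 0.200 M | 5.0 mM | 0.76 mM | 14 mM |  |

- Thursday's (time / min: product / %, substrate / %): 1.00: 0, 70.8; 2.50: 5.6, 48.9; 3.00: 7.8, 43.4; 5.00: 15.5, 25.8; 6.00: 19.1, 20.7; 8.00: 24.7, 13.8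
- Tuesday's (time / min: product / %, substrate / %): 0.417: 0.8, 88.6; 1.33: 1.5, 79.7; 2.50: 1.0, 69.4; 3.00: 1.5, 64.8; 5.00: 2.6, 53.2; 6.00: 5.1, 46.0; 8.00: 8.8, 37.4
- Saturday's (time / min: product / %, substrate / %): 1.50: 1.2, 70.1; 3.00: 2.3, 56.1; 5.00: 4.7, 39.4; 6.00: 3.9, 31.7; 8.00: 8.6, 23.6

(scatter of a reading: 1 percentage point)

1. apparent order in coupling partner when 20% of the substrate are converted (percent change of the rate of making product for one percent more coupling partner charged)
2. apparent order in free catalyst when 20% of the substrate are converted (percent change of the rate of making product for one percent more free catalyst charged)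

- the numbers in the tables scatter with a standard deviation of 1 percentage point
- no earlier run changes the charge of free catalyst; that part of a forecast is a guess

Two settings are asked about. The first is coupling partner. Saturday's product reads 1.2% at 1.50 min, close to the scatter of 1 percentage point, so the order is read late and assumed to hold at the conversion asked. Thursday's 24.7% and Tuesday's 8.8% at 8.00 min, interpolated in logarithms to Saturday's ligand, give 14.8%. Saturday, with half the partner, read 8.6% at 8.00 min, so this reckoning, made on accumulated product, gives an order of 0.784.

The second is free catalyst, which no run varied. This reckoning assumes that impurity takes catalyst one for one, leaving 4.24 mM, and that free catalyst goes as that amount divided by an offset plus the ligand in excess of it. Thursday and Tuesday give an offset of 4.96 mM. With substrate loss taken as indifferent to coupling partner, that predicts 0.186 /min for Saturday, which read 0.186 /min. Differentiating with ligand, impurity and offset held fixed gives 1.52 for the flask: this is the catalyst leverage, the percent change of free catalyst for one percent more catalyst charged. Product rate at fixed conversion is assumed to follow free catalyst, so in this reckoning the leverage is the order.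

The forecast gives 0.85 (0.45 to 1.2) and 1.6 (1 to 2.5), both slightly above this reckoning: “Catalyst order is inferred, not measured.”

The flask gives 0.76 and 1.6, both within the forecast's margins.

    free catalyst + impurity → spent catalyst (k = 154 /M/s)
    free catalyst + open intermediate ⇌ catalyst intermediate (K = 3.98 /M, k = 4.43 /M/s)
    free catalyst + added ligand ⇌ idle complex (K = 380 /M, k = 8.20 /M/s)
    coupling partner + catalyst intermediate → free catalyst + product (k = 1.56 /M/s)
    substrate + free catalyst → free catalyst + open intermediate (k = 3.42 /M/s)

With impurity as charged, free catalyst in the flask has a half-life of 0.0987 min by the step with impurity alone, while substrate's half-life by the step that makes open intermediate is 4.1 min at 2.62 min, and at 1.00 min impurity stands at 0% of its charge and spent catalyst at 15.2% of the catalyst charged, the 15.2% set aside in the reckoning. The leverage of 1.52 stands beside the order of 1.6, and at 5.00 min the flask holds idle complex, an off-cycle form, at 66.0% of the catalyst charged and free catalyst at 16.2%.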